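If I want to know where a flask stops, I count turnovers: how many substrate one reagent consumes before the loss of substrate stalls. The flasks, readings and question are these.

| flask | substrate | reagent | capture agent | remark | time |
|---|---|---|---|---|---|
| violet | 0.027 M | 0.144 M | 3.6 mM | run made earlier |  |
| grey | 0.52 M | 0.144 M | 3.6 mM | run made earlier |  |
| zeta | 0.040 M | 0.144 M | 3.60 mM |  | 8.0 d |
| gamma | 0.080 M | 0.144 M | 3.60 mM |  | 8.0 d |
| theta | 0.15 M | 0.144 M | 3.60 mM |  | 8.0 d |
| eta | 0.30 M | 0.144 M | 3.60 mM |  | 8.0 d |
| delta | 0.60 M | 0.144 M | 3.60 mM |  | 8.0 d |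

| run | time / d | target / % | substrate / % |
|---|---|---|---|
| violet | 0.625 | 18.2 | 30.3 |
| violet | 1.25 | 18.1 | 9.8 |
| violet | 1.67 | 14.6 | 4.2 |
| violet | 2.50 | 8.9 | 0.9 |
| violet | 3.00 | 6.0 | 0.4 |
| violet | 4.00 | 3.5 | 0.5 |
| grey | 0.333 | 1.9 | 69.2 |
| grey | 0.500 | 1.9 | 63.4 |
| grey | 0.833 | 1.0 | 57.6 |
| grey | 1.04 | 0.2 | 56.1 |
| grey | 1.67 | 0 | 54.8 |
| grey | 2.50 | 0.1 | 54.6 |
| grey | 4.00 | 0 | 53.6 |

(scatter of a reading: 0.3 percentage points)

- the analysis behind the earlier runs scatters by 0.3 percentage points, standard deviation
- "hardly changes" means that all values lie within two and a half points (for a concentration: within two and a half percent of the largest)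

- [target] at the end for zeta, gamma, theta, eta, delta, in this order
- the shape of the row from first to last (rises all the way / hardly changes / falls all the way / rises, then falls / falls, then rises)

In the violet run nearly all of the substrate has gone by 3.00 d, so that simulated run shows no stall. But the grey run levels off with 53.6% of its substrate remaining at 4.00 d, and that plateau gives the count. Substrate lost per reagent charged in grey comes to 1.68; I call this the reach of the reagent, a turnover count that carries the scatter of its readings.

So the reagent can take 1.61 times the theta charge, but less than the eta and delta charges. There I treat reagent as the limiting reagent, and I reckon that eta keeps 19.6% of its substrate and delta 59.8%. At 4.00 d grey holds 0% target beside its remaining substrate, while violet holds 3.5% at 4.00 d. So I expect the row to rise and then fall, turning near 0.241 M.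

The forecast gives 3.000 × 10⁻⁴ M, 0.001 M, 0.004 M, 1.000 × 10⁻⁵ M and 0 M, a row that rises, then falls. Its ground for eta and delta: “substrate survives and kills target, leaving essentially zero”.

The flasks give 4.62 × 10⁻⁴ M, 9.34 × 10⁻⁴ M, 0.00171 M, 3.70 × 10⁻⁴ M and 7.61 × 10⁻⁵ M, a row that rises, then falls, turning at 0.17 M.

    substrate + reagent → open intermediate + by-product (k = 0.00960 /M/min)
    open intermediate ⇌ target (K = 1.00, k = 0.00250 /min)
    open intermediate ⇌ isomer of the product (K = 45.0, k = 0.00100 /min)
    reagent + target → over-reaction product (k = 0.00230 /M/min)
    substrate + target → side product (k = 0.0220 /M/min)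
    open intermediate + capture agent → trapped intermediate (k = 0.00490 /M/min)

In zeta, target is made 3.48 times faster than it is used up at 0.341 d, each step taken net. At 8.00 d that ratio has dropped to 0.824, with target at 1.16% of the substrate charged. In delta, reagent stands at 0% at 8.00 d, with 59% of the substrate left beside the reach's 59.8%. In eta, with reagent also at 0%, 24% of the substrate is left, more than the reach's 19.6%, and by 80.0 d the substrate in eta has fallen to 12.7%, less than that reckoned share.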